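All constants are invented; what happens was integrated by code.

Litres first: the second phase has 1.0 times the volume of the first, so a share of the reagent charge reads the same in either phase.

    substrate + reagent in the reaction phase → target (k1 = 0.0180 /M/s)
    substrate + target → side product (k2 = 0.00964 /M/s)
    reagent in the reaction phase + target → over-reacted product (k3 = 0.0504 /M/s)
    reagent in the reaction phase ⇌ reagent in the second phase, rate k4*([reagent in the reaction phase] - [reagent in the second phase]/K4) per volume of the first phase (K4 = 5.9, k4 = 0.00473 /s)
    reagent in the reaction phase + protic impurity → quenched reagent (k5 = 0.0207 /M/s)

| setting | delta | eta | epsilon |
|---|---|---|---|
| substrate | 0.30 M | 0.50 M | 0.60 M |
| reagent in the second phase | 0.330 M | 0.330 M | 0.330 M |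
| protic impurity | 0.150 M | 0.150 M | 0.150 M |
| time | 8.0 min | 8.0 min | 8.0 min |
| volume of the second phase over the first | 1.0 | 1.0 | 1.0 |

- [target] at the end for delta, eta, epsilon, in this order
- how the row runs (rises, then falls / rises all the way / falls, then rises / falls all the way / hardly changes)

- a species is counted by the substrate in it: one side product counts as two
- in the second phase: reagent in the second phase; everything else is in the first
- charges count per volume of the first phase; a concentration in a rate is the amount of a species over the volume of its own phase; every rate counts per litre of the first phase
- "hardly changes" means that all values lie within two and a half points (for a concentration: within two and a half percent of the largest)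
- run time (delta): 8.0 min

The step to target needs substrate and reagent in the reaction phase, but substrate is charged above the level that reagent can reach at partition balance. So we hold substrate at its charge, and the step becomes pseudo-first-order in that reagent, which is the concentration to find.

The transfer line tells us how. At balance the reaction phase holds the second phase's content divided by 5.9, but in delta the step to target alone, at the charged substrate, halves the reagent in 2.1 min, faster than the 2.44 min in which the transfer alone halves a gap to balance, and the quench by protic impurity alone, at its charge, halves the reagent in 3.7 min. So in delta the reaction phase rests below balance, its two drains together being faster than the transfer.

Transfer coefficient over partition ratio, divided by the transfer coefficient plus both drains, gives 6.06% of the reagent charge in delta, 4.76% in eta and 4.30% in epsilon. That is the holding fraction: the share of the reagent charge standing in the reaction phase while feed equals drain, with the second phase, substrate and protic impurity at their charges and over-reaction left aside.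

Next, the side-product line. Target is made and lost in proportion to substrate, so substrate cancels from the level at which the two match. Leaving over-reaction aside, target climbs toward that balance level: 1.87 times the holding fraction times the reagent charge, which is 0.0373 M in delta, 0.0293 M in eta and 0.0265 M in epsilon. But target's half-life by that step shortens from 4.0 min in delta to 2.00 min in epsilon, against a run of 8.0 min. So the balance levels fall along the row while the climb quickens, and we commit to a row under these levels and to no shape.

The forecast gives 0.0195 M, 0.0205 M, 0.0202 M and rises, then falls, saying “the target settles near a balance between formation and loss to substrate”. It names a shape where we name none.

The flask gives target at the end of 0.0183 M, 0.0191 M, 0.0185 M: rises, then falls, turning at a substrate charge of 0.44 M. In delta at 3.38 min, target was still made 2.42 times faster than used up, each step taken net. Scaled by the second phase's remaining share, the holding fraction gives 4.65% of the reagent charge in delta at 8.00 min, and the flask holds 4.91%. In epsilon at 8.00 min the same product gives 3.20%, and the flask holds 3.44%.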